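The constants of this flask are hidden, but one can be read from its own readings: the selectivity factor s, the logarithm of the fraction of left-handed substrate left over the logarithm of the fraction of right-handed substrate left, 2.53 from Saturday's reading at 1.04 d.

| setting | Saturday's | Monday's | flask |
|---|---|---|---|
| left-handed substrate | 0.020 M | 0.013 M | 0.020 M |
| right-handed substrate | 0.020 M | 0.013 M | 0.020 M |
| solid reagent | 0.060 M | 0.060 M | 0.0600 M |
| free catalyst | 2.4 mM | 2.4 mM | 2.4 mM |
| impurity | 0.45 mM | 0.45 mM | 0.45 mM |
| remark | the very flask that is asked about, followed so far | run made earlier |  |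
| time |  |  | 6.0 d |

| run | time / d | right-handed substrate / % | left-handed substrate / % | left-handed product / % |
|---|---|---|---|---|
| Saturday's | 0.333 | 43.7 | 36.4 | 11.8 |
| Saturday's | 0.625 | 41.3 | 26.3 | 22.7 |
| Saturday's | 1.04 | 31.0 | 14.9 | 35.1 |
| Saturday's | 1.25 | 27.4 | 10.0 | 40.1 |
| Saturday's | 1.67 | 18.1 | 6.3 | 43.6 |
| Saturday's | 2.08 | 14.6 | 2.9 | 46.9 |
| Saturday's | 2.50 | 11.7 | 0 | 49.9 |
| Monday's | 0.333 | 44.9 | 34.2 | 13.5 |
| Monday's | 0.625 | 37.4 | 23.0 | 27.8 |
| Monday's | 1.04 | 27.1 | 11.4 | 36.5 |
| Monday's | 1.25 | 24.8 | 8.1 | 42.6 |
| Monday's | 1.67 | 16.2 | 1.2 | 45.7 |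
| Monday's | 2.08 | 13.3 | 1.2 | 49.0 |
| Monday's | 2.50 | 8.0 | 2.0 | 49.7 |

(readings scatter by 1 percentage point)

- whether the excess of right-handed substrate over left-handed substrate among what is left of the two reaches 98% by 6.0 d (yes / no)
- the highest excess of right-handed substrate over left-handed substrate among what is left of the two up to 6.0 d

- free catalyst is single-handed; left-handed substrate and right-handed substrate are mirror images of each other, charged as a racemate, each of them at the stated concentration
- given per volume of solution although it is solid: solid reagent
- at the start none of the solid reagent is in solution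

You take over Saturday's flask. At 2.50 d it read 11.7% right-handed substrate, 0% left-handed substrate and 49.9% left-handed product. With s, the wanted 98% needs the right-handed substrate down to 2.49% of the charge, so don't work the flask up yet, because the reading stands above that. Replace its curve by a mean constant k, read from the charge to the last reading: 0.581 d⁻¹ brings you there at 5.16 d. The mean has an error, since the stretch after 1.04 d reads 0.667 d⁻¹, and that gives 4.82 d. Both reckoned times lie before 6.0 d, so I reckon yes, with 99.0% at the end by the mean k. The forecast gives yes and 99%, with the caution “The margin is modest”.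

The flask gives yes and 99.1%. It reached the wanted excess at 4.77 d, with 1.97% of right-handed substrate left, less than the reckoned residue.

    partner + free catalyst + left-handed substrate → free catalyst + left-handed product (k = 2.07 M⁻² s⁻¹)
    partner + free catalyst + right-handed substrate → free catalyst + right-handed product (k = 0.855 M⁻² s⁻¹)
    partner ⇌ dormant form (K = 4.91, k = 1.62 × 10⁻⁵ s⁻¹)
    free catalyst + impurity → spent catalyst (k = 4.52 M⁻¹ s⁻¹)
    solid reagent ⇌ partner, rate k5*(cs5 - [partner]) while solid is left; crystals form when [partner] > cs5 (solubility = 8.00 mM, k = 6.94 × 10⁻⁵ s⁻¹)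

On Monday's flask, s turns the 24.8% of right-handed substrate read at 1.25 d into 8.48% of left-handed substrate, and the reading there is 8.1%.

Readings and results were generated by integration with constants of no real substance; the scatter is artificial.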